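**Plan**

1. Tetralin numbering is used throughout: C1 aryl methine, C2/C3 bearing CH2OH, C4 methylene, C4a/C8a fusion carbons, C6 OMe, C7/C8 OH; ring A is the arene, ring B the saturated ring.
2. Enabling feature: ring B (C1–C2–C3–C4–C4a–C8a) is a cyclohexene whose C4a=C8a bond belongs to arene ring A and whose trans C2/C3 pair is a reduced fumarate. The retrosynthesis therefore cuts C1–C2 and C3–C4 (retro-Diels–Alder), after returning the two CH2OH groups to esters and the three phenols to benzyl ethers.
3. The diene, an α-aryl o-quinodimethane, is stored as a cyclic sulfone. Cutting its two C–S bonds leads to a diol, and cutting C1–C8a leads to an aryllithium from brominated 5-hydroxyvanillin plus O-benzylvanillin.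
4. Forward order: ring A building block (steps 1–4), C1–C8a bond (step 5), five-membered sulfur ring (steps 6–8), ring B by cycloaddition with the lactate fumarate (steps 9–10), reduction and debenzylation (steps 11–12).
5. Stereochemistry: C2/C3 trans from the E-fumarate, C1 trans to C2 from exo placement of the C2 ester, absolute sense from the (S)-lactate auxiliaries. The racemic sulfone centre is erased in the planar diene, and no later step touches the three centres.

Key step: step 10

Assumption: the (S)-lactate groups are taken to lead, in the exo transition state, to (1S,2R,3R)-17; this sense cannot be derived with certainty on paper and is to be confirmed on the first batch by X-ray analysis of 17, whose lactate centres serve as internal reference.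

**Route**

Step 1
Reactants: 1 5-hydroxyvanillin (3,4-dihydroxy-5-methoxybenzaldehyde)
Product: 2 4-(benzyloxy)-3-hydroxy-5-methoxybenzaldehyde
Conditions: BnBr (1.05 equiv), NaHCO3, DMF, 40 °C
Reagents that add atoms: benzyl bromide, BrCc1ccccc1
Why: Williamson etherification under weak-base control, in which only the 4-hydroxyl (para to the formyl group, hence the more acidic phenol) is ionized and benzylated, leaving the 3-hydroxyl free to direct the next step.

Step 2
Reactants: 2 4-(benzyloxy)-3-hydroxy-5-methoxybenzaldehyde
Product: 3 4-(benzyloxy)-2-bromo-3-hydroxy-5-methoxybenzaldehyde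
Conditions: NBS (1.0 equiv), i-Pr2NH (cat.), CH2Cl2, 0 °C
Reagents that add atoms: N-bromosuccinimide, O=C1CCC(=O)N1Br
Why: Amine-mediated ortho-selective electrophilic bromination of a phenol, directed to C2 because it is the only free position ortho to the hydroxyl and is also para to the methoxy group, the same sense as the established ortho-bromination of isovanillin-type 3-hydroxybenzaldehydes.

Step 3
Reactants: 3 4-(benzyloxy)-2-bromo-3-hydroxy-5-methoxybenzaldehyde
Product: 4 3,4-bis(benzyloxy)-2-bromo-5-methoxybenzaldehyde
Conditions: BnBr (1.2 equiv), K2CO3, DMF, 60 °C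
Reagents that add atoms: benzyl bromide, BrCc1ccccc1
Why: Williamson etherification of the remaining phenol in a dipolar aprotic solvent, under which neither the aryl bromide nor the aldehyde reacts.

Step 4
Reactants: 4 3,4-bis(benzyloxy)-2-bromo-5-methoxybenzaldehyde
Product: 5 [3,4-bis(benzyloxy)-2-bromo-5-methoxyphenyl]methanol
Conditions: NaBH4, THF–MeOH, 0 °C
Reagents that add atoms: none
Why: Chemoselective hydride reduction of the aldehyde that leaves the aryl bromide and benzyl ethers untouched and gives an alcohol that protects itself as its lithium alkoxide in step 5.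

Step 5
Reactants: 5 [3,4-bis(benzyloxy)-2-bromo-5-methoxyphenyl]methanol; 6 4-(benzyloxy)-3-methoxybenzaldehyde (O-benzylvanillin)
Product: 8 racemic [2,3-bis(benzyloxy)-6-(hydroxymethyl)-4-methoxyphenyl][4-(benzyloxy)-3-methoxyphenyl]methanol, via dilithio alkoxide 7 (not isolated)
Conditions: n-BuLi (2.1 equiv), THF, −78 °C; then 6, −78 → 0 °C; H2O quench
Reagents that add atoms: none
Why: O-deprotonation followed by bromine–lithium exchange gives an o-lithiobenzyl alkoxide whose aryllithium adds 1,2 to the aldehyde and forms the C1–C8a bond, the new carbinol centre being racemic and of no consequence because it is planarized in step 10.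

Step 6
Reactants: 8 racemic [2,3-bis(benzyloxy)-6-(hydroxymethyl)-4-methoxyphenyl][4-(benzyloxy)-3-methoxyphenyl]methanol
Product: 9 racemic 3,4-bis(benzyloxy)-2-{bromo[4-(benzyloxy)-3-methoxyphenyl]methyl}-1-(bromomethyl)-5-methoxybenzene
Conditions: PBr3 (1.0 equiv), CH2Cl2, 0 °C; cold NaHCO3 wash, used crude at once
Reagents that add atoms: phosphorus tribromide, BrP(Br)Br
Why: Conversion of both benzylic alcohols to bromides through phosphite esters (SN2 at the primary carbon, SN1-like at the doubly benzylic carbon), the classical entry to o-xylylene dibromides.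

Step 7
Reactants: 9 racemic 3,4-bis(benzyloxy)-2-{bromo[4-(benzyloxy)-3-methoxyphenyl]methyl}-1-(bromomethyl)-5-methoxybenzene
Product: 10 racemic 6,7-bis(benzyloxy)-1-[4-(benzyloxy)-3-methoxyphenyl]-5-methoxy-1,3-dihydrobenzo[c]thiophene
Conditions: Na2S·9H2O (1.2 equiv), Bu4NHSO4 (cat.), CH2Cl2–H2O, rt
Reagents that add atoms: sodium sulfide, [Na+].[Na+].[S-2]
Why: Double nucleophilic substitution by sulfide under phase transfer closes the five-membered ring (5-exo-tet in the second displacement), and keeping the labile dibromide in the organic phase limits its hydrolysis.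

Step 8
Reactants: 10 racemic 6,7-bis(benzyloxy)-1-[4-(benzyloxy)-3-methoxyphenyl]-5-methoxy-1,3-dihydrobenzo[c]thiophene
Product: 12 racemic 6,7-bis(benzyloxy)-1-[4-(benzyloxy)-3-methoxyphenyl]-5-methoxy-1,3-dihydrobenzo[c]thiophene 2,2-dioxide, via sulfoxide 11 (not isolated)
Conditions: mCPBA (2.2 equiv), CH2Cl2, 0 °C → rt
Reagents that add atoms: 3-chloroperbenzoic acid, OOC(=O)c1cccc(Cl)c1
Why: Stepwise peracid oxidation at sulfur (sulfide to sulfoxide to sulfone), which is far faster than any attack on the alkoxy arenes or the benzyl ethers.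

Step 9
Reactants: 13 fumaryl chloride; 14 methyl (S)-lactate (2.2 equiv)
Product: 15 bis[(2S)-1-methoxy-1-oxopropan-2-yl] (2E)-but-2-enedioate
Conditions: toluene, 80 °C, N2 sweep (HCl expelled), no base
Reagents that add atoms: none
Why: Nucleophilic acyl substitution of the diacid chloride by the secondary alcohol, run without base so that neither the E double bond nor the lactate stereocentres (not involved in the bond change) are disturbed.

Step 10
Reactants: 12 racemic 6,7-bis(benzyloxy)-1-[4-(benzyloxy)-3-methoxyphenyl]-5-methoxy-1,3-dihydrobenzo[c]thiophene 2,2-dioxide; 15 bis[(2S)-1-methoxy-1-oxopropan-2-yl] (2E)-but-2-enedioate (3 equiv)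
Product: 17 bis[(2S)-1-methoxy-1-oxopropan-2-yl] (1S,2R,3R)-7,8-bis(benzyloxy)-1-[4-(benzyloxy)-3-methoxyphenyl]-6-methoxy-1,2,3,4-tetrahydronaphthalene-2,3-dicarboxylate, via outward-aryl o-quinodimethane 16 (not isolated)
Conditions: 1,2-dichlorobenzene (degassed), 180 °C, slow Ar stream; chromatography, then crystallization
Reagents that add atoms: none
Why: Heating drives a cheletropic loss of SO2 from 12 in which the C1 aryl group rotates outward, away from the CH2 terminus, to give the transient o-quinodimethane 16, in which the stereocentre of the racemic sulfone no longer exists. The closest known reaction type is the sulfone-thermolysis/o-quinodimethane Diels–Alder route to 1-aryltetralin lignans with fumarate esters, including fumarates of α-hydroxy esters as chiral dienophiles. Ring B closes by an intermolecular, concerted, suprafacial [4+2] cycloaddition that forms C1–C2 and C3–C4 together and is driven by the return of aromaticity to ring A. C2 and C3 come out trans because the E geometry of the fumarate is transferred stereospecifically; C1 is set trans to C2 by exo placement of the C2 ester (the C3 ester then lies endo under ring A), which should be favoured because the aryl group, twisted out of the diene plane by the peri benzyloxy group at C8, crowds the endo position next to C1; the absolute sense comes from the two (S)-lactate groups, which make the two faces of the fumarate diastereotopic. The step thus needs outward rotation of the aryl group, exo selectivity for the C2 ester and one fumarate face, secured respectively by the clash of an inward aryl with the methylene terminus, by the twisted aryl group and by the auxiliaries. Because the auxiliaries stay in the product, every stereoisomer formed is a diastereomer of 17, and 17 is isolated pure at this stage; this matters because a 1,2-cis adduct formed on the same fumarate face would carry the opposite C1 configuration and must not be carried on.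

Step 11
Reactants: 17 bis[(2S)-1-methoxy-1-oxopropan-2-yl] (1S,2R,3R)-7,8-bis(benzyloxy)-1-[4-(benzyloxy)-3-methoxyphenyl]-6-methoxy-1,2,3,4-tetrahydronaphthalene-2,3-dicarboxylate
Product: 18 [(1S,2R,3R)-7,8-bis(benzyloxy)-1-[4-(benzyloxy)-3-methoxyphenyl]-6-methoxy-1,2,3,4-tetrahydronaphthalene-2,3-diyl]dimethanol
Conditions: LiAlH4 (5 equiv), THF, 0 °C → rt; H2O/NaOH work-up
Reagents that add atoms: none
Why: LiAlH4 ester reduction of all four ester carbonyls turns the ring carboxylates into the C2/C3 hydroxymethyl groups and releases the auxiliaries as (S)-propane-1,2-diol, and because hydride addition is much faster than enolization, C2 and C3 keep their configuration while the benzyl ethers are inert.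

Step 12
Reactants: 18 [(1S,2R,3R)-7,8-bis(benzyloxy)-1-[4-(benzyloxy)-3-methoxyphenyl]-6-methoxy-1,2,3,4-tetrahydronaphthalene-2,3-diyl]dimethanol
Product: 19 (1S,2R,3R)-1-(4-hydroxy-3-methoxyphenyl)-2,3-bis(hydroxymethyl)-6-methoxy-1,2,3,4-tetrahydronaphthalene-7,8-diol (target)
Conditions: H2 (1 atm), 10% Pd/C, EtOAc–MeOH, rt; filtration under Ar
Reagents that add atoms: none
Why: Catalytic hydrogenolysis of the three aryl benzyl ethers under neutral conditions, which touches neither the C1–aryl bonds, the primary alcohols nor any stereocentre.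

**Compound list**

1 | 5-hydroxyvanillin (3,4-dihydroxy-5-methoxybenzaldehyde) | COc1cc(C=O)cc(O)c1O | starting material
2 | 4-(benzyloxy)-3-hydroxy-5-methoxybenzaldehyde | COc1cc(C=O)cc(O)c1OCc1ccccc1 | intermediate
3 | 4-(benzyloxy)-2-bromo-3-hydroxy-5-methoxybenzaldehyde | COc1cc(C=O)c(Br)c(O)c1OCc1ccccc1 | intermediate
4 | 3,4-bis(benzyloxy)-2-bromo-5-methoxybenzaldehyde | COc1cc(C=O)c(Br)c(OCc2ccccc2)c1OCc1ccccc1 | intermediate
5 | [3,4-bis(benzyloxy)-2-bromo-5-methoxyphenyl]methanol | COc1cc(CO)c(Br)c(OCc2ccccc2)c1OCc1ccccc1 | intermediate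
6 | 4-(benzyloxy)-3-methoxybenzaldehyde (O-benzylvanillin) | COc1cc(C=O)ccc1OCc1ccccc1 | starting material
7 | lithium [3,4-bis(benzyloxy)-2-lithio-5-methoxyphenyl]methanolate | COc1cc(CO[Li])c([Li])c(OCc2ccccc2)c1OCc1ccccc1 | intermediate (not isolated)
8 | racemic [2,3-bis(benzyloxy)-6-(hydroxymethyl)-4-methoxyphenyl][4-(benzyloxy)-3-methoxyphenyl]methanol | COc1cc(CO)c(C(O)c2ccc(OCc3ccccc3)c(OC)c2)c(OCc2ccccc2)c1OCc1ccccc1 | intermediate
9 | racemic 3,4-bis(benzyloxy)-2-{bromo[4-(benzyloxy)-3-methoxyphenyl]methyl}-1-(bromomethyl)-5-methoxybenzene | COc1cc(CBr)c(C(Br)c2ccc(OCc3ccccc3)c(OC)c2)c(OCc2ccccc2)c1OCc1ccccc1 | intermediate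
10 | racemic 6,7-bis(benzyloxy)-1-[4-(benzyloxy)-3-methoxyphenyl]-5-methoxy-1,3-dihydrobenzo[c]thiophene | COc1cc(C2c3c(cc(OC)c(OCc4ccccc4)c3OCc3ccccc3)CS2)ccc1OCc1ccccc1 | intermediate
11 | 6,7-bis(benzyloxy)-1-[4-(benzyloxy)-3-methoxyphenyl]-5-methoxy-1,3-dihydrobenzo[c]thiophene 2-oxide (diastereomer mixture) | COc1cc(C2c3c(cc(OC)c(OCc4ccccc4)c3OCc3ccccc3)CS2=O)ccc1OCc1ccccc1 | intermediate (not isolated)
12 | racemic 6,7-bis(benzyloxy)-1-[4-(benzyloxy)-3-methoxyphenyl]-5-methoxy-1,3-dihydrobenzo[c]thiophene 2,2-dioxide | COc1cc(C2c3c(cc(OC)c(OCc4ccccc4)c3OCc3ccccc3)CS2(=O)=O)ccc1OCc1ccccc1 | intermediate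
13 | fumaryl chloride | O=C(Cl)/C=C/C(=O)Cl | starting material
14 | methyl (S)-lactate | C[C@H](O)C(=O)OC | starting material
15 | bis[(2S)-1-methoxy-1-oxopropan-2-yl] (2E)-but-2-enedioate | COC(=O)[C@H](C)OC(=O)/C=C/C(=O)O[C@@H](C)C(=O)OC | intermediate
16 | (6Z)-1,2-bis(benzyloxy)-6-{[4-(benzyloxy)-3-methoxyphenyl]methylidene}-3-methoxy-5-methylidenecyclohexa-1,3-diene (aryl outward, trans to the methylidene-bearing ring carbon; the descriptor is Z only because C8 carries oxygen) | C=C1C=C(OC)C(OCc2ccccc2)=C(OCc2ccccc2)/C1=C\c1ccc(OCc2ccccc2)c(OC)c1 | intermediate (not isolated)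
17 | bis[(2S)-1-methoxy-1-oxopropan-2-yl] (1S,2R,3R)-7,8-bis(benzyloxy)-1-[4-(benzyloxy)-3-methoxyphenyl]-6-methoxy-1,2,3,4-tetrahydronaphthalene-2,3-dicarboxylate | COc1cc([C@H]2c3c(cc(OC)c(OCc4ccccc4)c3OCc3ccccc3)C[C@@H](C(=O)O[C@@H](C)C(=O)OC)[C@@H]2C(=O)O[C@@H](C)C(=O)OC)ccc1OCc1ccccc1 | intermediate
18 | [(1S,2R,3R)-7,8-bis(benzyloxy)-1-[4-(benzyloxy)-3-methoxyphenyl]-6-methoxy-1,2,3,4-tetrahydronaphthalene-2,3-diyl]dimethanol | COc1cc([C@H]2c3c(cc(OC)c(OCc4ccccc4)c3OCc3ccccc3)C[C@@H](CO)[C@@H]2CO)ccc1OCc1ccccc1 | intermediate
19 | (1S,2R,3R)-1-(4-hydroxy-3-methoxyphenyl)-2,3-bis(hydroxymethyl)-6-methoxy-1,2,3,4-tetrahydronaphthalene-7,8-diol | COc1cc([C@H]2c3c(cc(OC)c(O)c3O)C[C@@H](CO)[C@@H]2CO)ccc1O | target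

**Step count**

Total: 12 steps. Longest linear sequence: 11 steps (steps 1–8, 10, 11, 12) from 5-hydroxyvanillin; step 9 is a one-step side branch.

**Steps most likely to fail**

1. Step 10. The cycloaddition may show insufficient exo preference for the C2 ester, or insufficient face discrimination at 180 °C, so that little pure 17 can be separated. The peri benzyloxy group may also slow the outward rotation of the aryl group and favour diene decomposition over capture.
Fallback: the fallback uses the endo mode and thermodynamic correction instead of kinetic exo control. It sets out from sulfone 12 and fumaryl chloride 13. Commercial methyl (R)-lactate and 13 would give bis[(2R)-1-methoxy-1-oxopropan-2-yl] (2E)-but-2-enedioate F1. Thermolysis of 12 with it should deliver, as the endo counterpart on the mirror-image fumarate face, bis[(2R)-1-methoxy-1-oxopropan-2-yl] (1S,2S,3S)-7,8-bis(benzyloxy)-1-[4-(benzyloxy)-3-methoxyphenyl]-6-methoxy-1,2,3,4-tetrahydronaphthalene-2,3-dicarboxylate F2 (1,2-cis, 2,3-trans, correct C1), which is isolated as a single diastereomer. NaOMe in MeOH at reflux would then transesterify and epimerize both α-ester centres (C1 cannot enolize) to the all-equatorial dimethyl (1S,2R,3R)-7,8-bis(benzyloxy)-1-[4-(benzyloxy)-3-methoxyphenyl]-6-methoxy-1,2,3,4-tetrahydronaphthalene-2,3-dicarboxylate F3. LiAlH4 reduction of that diester rejoins the route at diol 18.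

2. Step 6. The electron-rich diaryl carbinol may ionize and be captured by the neighbouring hydroxymethyl oxygen (cyclic ether formation) before bromide is installed, and the doubly benzylic bromide may hydrolyse or decompose during work-up.
Fallback: the dibromide is avoided altogether. Setting out from diol 8, direct thionation with Lawesson's reagent (toluene, 80 °C) should give the cyclic sulfide. This is a known conversion of 1,2-benzenedimethanols into 1,3-dihydrobenzo[c]thiophenes, which runs through a benzylic thiol and intramolecular capture of the diarylmethyl cation. The route is rejoined at sulfide 10; this fallback makes no compound outside the list (none F0).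

3. Step 2. Bromination may occur para instead of ortho to the free phenol, or at both positions, giving the wrong connection point for C8a.
Fallback: the roles of the two fragments are reversed and the carbon substituent is introduced by phenol-directed formylation. Setting out from 2, NaBH4 reduction would give 2-(benzyloxy)-5-(hydroxymethyl)-3-methoxyphenol F4. Magnesium-mediated ortho-formylation (MgCl2, Et3N, paraformaldehyde, MeCN, reflux), which can only take place at the single free carbon ortho to the phenol, would give 3-(benzyloxy)-2-hydroxy-6-(hydroxymethyl)-4-methoxybenzaldehyde F5. Benzylation (BnBr, K2CO3, DMF) would give 2,3-bis(benzyloxy)-6-(hydroxymethyl)-4-methoxybenzaldehyde F6. Addition of [4-(benzyloxy)-3-methoxyphenyl]magnesium bromide F7 (2.2 equiv, prepared from commercial 1-(benzyloxy)-4-bromo-2-methoxybenzene and Mg in THF) would then give diol 8, where the route is rejoined; steps 3–5 are bypassed.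

**Further compounds**

F1 | step 10 | bis[(2R)-1-methoxy-1-oxopropan-2-yl] (2E)-but-2-enedioate | COC(=O)[C@@H](C)OC(=O)/C=C/C(=O)O[C@H](C)C(=O)OC
F2 | step 10 | bis[(2R)-1-methoxy-1-oxopropan-2-yl] (1S,2S,3S)-7,8-bis(benzyloxy)-1-[4-(benzyloxy)-3-methoxyphenyl]-6-methoxy-1,2,3,4-tetrahydronaphthalene-2,3-dicarboxylate | COc1cc([C@H]2c3c(cc(OC)c(OCc4ccccc4)c3OCc3ccccc3)C[C@H](C(=O)O[C@H](C)C(=O)OC)[C@H]2C(=O)O[C@H](C)C(=O)OC)ccc1OCc1ccccc1
F3 | step 10 | dimethyl (1S,2R,3R)-7,8-bis(benzyloxy)-1-[4-(benzyloxy)-3-methoxyphenyl]-6-methoxy-1,2,3,4-tetrahydronaphthalene-2,3-dicarboxylate | COc1cc([C@H]2c3c(cc(OC)c(OCc4ccccc4)c3OCc3ccccc3)C[C@@H](C(=O)OC)[C@@H]2C(=O)OC)ccc1OCc1ccccc1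
F0 | step 6 | none | none
F4 | step 2 | 2-(benzyloxy)-5-(hydroxymethyl)-3-methoxyphenol | COc1cc(CO)cc(O)c1OCc1ccccc1
F5 | step 2 | 3-(benzyloxy)-2-hydroxy-6-(hydroxymethyl)-4-methoxybenzaldehyde | COc1cc(CO)c(C=O)c(O)c1OCc1ccccc1
F6 | step 2 | 2,3-bis(benzyloxy)-6-(hydroxymethyl)-4-methoxybenzaldehyde | COc1cc(CO)c(C=O)c(OCc2ccccc2)c1OCc1ccccc1
F7 | step 2 | [4-(benzyloxy)-3-methoxyphenyl]magnesium bromide | COc1cc([Mg]Br)ccc1OCc1ccccc1
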